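The run of this flask lasts far longer than any of its reversible steps takes to relax, so you can start from that comparison.

    intermediate D ⇌ intermediate E (K1 = 0.41, k1 = 0.21 min⁻¹)
    substrate ⇌ intermediate B (K2 = 1.1, k2 = 0.21 min⁻¹)
    substrate → intermediate A (k3 = 0.48 min⁻¹)
    intermediate C ⇌ product (K4 = 0.68, k4 = 0.18 min⁻¹)
    intermediate C → intermediate D (k5 = 1.1 min⁻¹)
    intermediate A ⇌ intermediate C (K6 = 0.14, k6 = 0.30 min⁻¹)

substrate 0.20 M; time 5.0 h

- the reaction counts as stopped when no species that holds the substrate changes by six tenths of a point or more over the second half of the time
- run time (flask): 5.0 h

1. at 5.0 h, what has stopped the reaction, if anything has (forward and back rates have come level / it is still moving / all of the substrate has reacted)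
2. how much intermediate D there is at 5.0 h, in percent of the substrate charged

Climb the ladder by hand from the quickest rung. Intermediate A and intermediate C relax towards each other with a half-life of 0.284 min, and intermediate C leaves for intermediate D with a half-life of 0.63 min. Because intermediate C falls back to intermediate A at 2.14 min⁻¹ per unit of intermediate C, faster than intermediate A climbs at 0.30 min⁻¹, you should expect intermediate A to be the resting state and intermediate C a thin passage. One rung up, intermediate D and intermediate E relax with a half-life of 0.960 min. Next, the substrate and intermediate B empty together, and the slow root of their coupled losses gives a half-life of 5.75 min.

The top rung is the drain of intermediate A. It climbs at k6, but with product set aside, the part k5/(k5+k6/K6) of what reaches intermediate C goes on, which gives 0.102 min⁻¹ and a half-life of 6.81 min. The run holds 44.0 such half-lives, and the substrate empties faster than intermediate A drains, so I expect all of the substrate to have reacted by the end. The charge should then stand in the pair of intermediate D and intermediate E, in balance because that pair relaxes faster than it is fed. The quantity to carry is the split, the part of the pair standing as intermediate E, K1 over one plus K1: 29.1 %. The rest is intermediate D, so I commit to 70.9 %.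

The forecast says all of the substrate has reacted and 70.9 %, on the ground that “the substrate and all upstream intermediates are gone by 5 h”. It puts the slowest relaxation at roughly 0.09 per minute, against my 0.102 min⁻¹, reckoned with product set aside.

The simulation gives all of the substrate has reacted for this flask, with 0 % of the substrate left, intermediate D at 70.9 % and intermediate E at 29.1 %. A much shorter run is what would make the forecast wrong: at 0.500 h this flask held 62.4 % intermediate D and 9.68 % intermediate A, though the answer keeps within 5 points down to at least 0.62 h. Now take the neighbouring flask, charged with 0.080 M of substrate. Its steps are first order, so the run again holds 44.0 half-lives and the split again gives 29.1 %, and that flask shows 0 % substrate left, intermediate E at 29.1 % and intermediate D at 70.9 %.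

The numbers of this flask were set for the occasion.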